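**Retrosynthetic overview**
- The target comes from its tris-MOM ether. C2 is secured as S by a Ru-catalysed transfer-hydrogenative kinetic resolution of the C2-epimer pair.
- Ring C is the only ring formed, and it is formed last, by 6-endo oxa-Michael closure of a 2'-hydroxychalcone whose other ortho oxygen is blocked as a MOM ether.
- The chalcone comes from a Claisen–Schmidt aldol condensation (key C–C bond) of the ring A methyl ketone carrying the lavandulyl chain with the ring B aldehyde 2,6-bis(methoxymethoxy)benzaldehyde.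
- The ring A ketone comes from a Negishi coupling of (S)-lavandulylzinc iodide with a 3-iodoacetophenone. The lavandulyl unit comes from an Evans deconjugative α-prenylation of an N-senecioyl oxazolidinone.
- Rings A and B are bought as benzenes (2,6-dihydroxy-4-methoxyacetophenone and resorcinol).

Assumption: 1-(2,6-dihydroxy-4-methoxyphenyl)ethan-1-one is taken as a catalogue compound; the side-chain stereocentre keeps one geometry throughout, but its descriptor is S in the imide, alcohol, iodide and zinc reagent and R once the chain is attached to the arene, because the CIP priorities change.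

**Step 1**
Reactants: 1 (4S)-4-benzyl-1,3-oxazolidin-2-one; 2 3-methylbut-2-enoyl chloride
Product: 4 (4S)-4-benzyl-3-(3-methylbut-2-enoyl)-1,3-oxazolidin-2-one, via lithium oxazolidinide 3 (not isolated)
Conditions: n-BuLi (1.0 equiv), THF, −78 °C; then 2, −78 → 0 °C
Reagents that add atoms: none
Why: N-acylation of the lithiated Evans auxiliary by the acid chloride is fast at low temperature and does not touch the auxiliary stereocentre.

**Step 2**
Reactants: 4 (4S)-4-benzyl-3-(3-methylbut-2-enoyl)-1,3-oxazolidin-2-one; 5 1-bromo-3-methylbut-2-ene (prenyl bromide)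
Product: 7 (4S)-4-benzyl-3-[(2S)-5-methyl-2-(prop-1-en-2-yl)hex-4-enoyl]-1,3-oxazolidin-2-one, via sodium dienolate 6 (not isolated)
Conditions: NaN(SiMe3)2 (1.05 equiv), THF, −78 °C, 45 min; then 5 (2 equiv), −78 → −45 °C; AcOH quench at −78 °C; chromatography to a single diastereomer
Reagents that add atoms: none
Why: Evans asymmetric alkylation in its deconjugative form: γ-deprotonation gives the chelated Z(O) dienolate, which is prenylated at the α-carbon on the face opposite the benzyl group (same sense as the propionyl/allyl iodide case), setting the lavandulyl stereocentre as 2S.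

**Step 3**
Reactants: 7 (4S)-4-benzyl-3-[(2S)-5-methyl-2-(prop-1-en-2-yl)hex-4-enoyl]-1,3-oxazolidin-2-one
Product: 8 (2S)-5-methyl-2-(prop-1-en-2-yl)hex-4-en-1-ol ((S)-lavandulol)
Conditions: LiBH4 (2 equiv), H2O (1.1 equiv), Et2O, 0 °C
Reagents that add atoms: none
Why: Reductive cleavage of the imide by hydride attack at the exocyclic carbonyl gives the primary alcohol under non-basic conditions, so the doubly activated α-stereocentre and both alkenes survive.

**Step 4**
Reactants: 8 (2S)-5-methyl-2-(prop-1-en-2-yl)hex-4-en-1-ol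
Product: 9 (3S)-3-(iodomethyl)-2,6-dimethylhepta-1,5-diene ((S)-lavandulyl iodide)
Conditions: PPh3, imidazole, I2, CH2Cl2, 0 °C → rt
Reagents that add atoms: iodine, [I][I]
Why: Appel-type iodination proceeds by SN2 at the primary CH2, one carbon away from the stereocentre, which is therefore untouched.

**Step 5**
Reactants: 10 1-(2,6-dihydroxy-4-methoxyphenyl)ethan-1-one
Product: 11 1-[2-hydroxy-4-methoxy-6-(methoxymethoxy)phenyl]ethan-1-one
Conditions: MOMCl (1.2 equiv), i-Pr2NEt (1.5 equiv), CH2Cl2, 0 °C → rt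
Reagents that add atoms: chloromethyl methyl ether, COCCl
Why: Williamson-type etherification of the C2-symmetric diol stops at the mono-ether because the remaining phenol is locked in a hydrogen bond to the ketone.

**Step 6**
Reactants: 11 1-[2-hydroxy-4-methoxy-6-(methoxymethoxy)phenyl]ethan-1-one
Product: 12 1-[2-hydroxy-3-iodo-4-methoxy-6-(methoxymethoxy)phenyl]ethan-1-one
Conditions: BnMe3N+ ICl2− (1.05 equiv), NaHCO3 (3 equiv), CH2Cl2/MeOH 5:2, rt
Reagents that add atoms: benzyltrimethylammonium dichloroiodate, C[N+](C)(C)Cc1ccccc1.Cl[I-]Cl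
Why: Electrophilic aromatic iodination goes ortho to the free chelated phenol at C3, the less hindered open position (as with 2-hydroxy-4,6-dimethoxyacetophenone), the bicarbonate buffer protects the MOM ether, and the regiochemistry is confirmed by NOE from the remaining ArH to both OCH3 and OCH2O.

**Step 7**
Reactants: 12 1-[2-hydroxy-3-iodo-4-methoxy-6-(methoxymethoxy)phenyl]ethan-1-one
Product: 13 2-acetyl-6-iodo-5-methoxy-3-(methoxymethoxy)phenyl acetate
Conditions: Ac2O, pyridine, DMAP (cat.), rt → 40 °C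
Reagents that add atoms: acetic anhydride, CC(=O)OC(C)=O
Why: DMAP-catalysed O-acetylation masks the acidic phenol so that it does not quench the organozinc in the next step, and the acetate falls off again under the aldol conditions.

**Step 8**
Reactants: 9 (3S)-3-(iodomethyl)-2,6-dimethylhepta-1,5-diene; 13 2-acetyl-6-iodo-5-methoxy-3-(methoxymethoxy)phenyl acetate
Product: 15 2-acetyl-5-methoxy-3-(methoxymethoxy)-6-[(2R)-5-methyl-2-(prop-1-en-2-yl)hex-4-en-1-yl]phenyl acetate, via alkylzinc iodide 14 (not isolated)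
Conditions: 9 (1.3 equiv), Zn dust (activated by BrCH2CH2Br/Me3SiCl), LiCl, THF, 40 °C; then 13, Pd(OAc)2 (4 mol %), SPhos (8 mol %), THF, 25 → 50 °C
Reagents that add atoms: none
Why: Zinc insertion into the primary iodide followed by Negishi cross-coupling forms the ArCH2–CH bond; the bulky biaryl phosphine handles di-ortho-substituted aryl iodides, the organozinc tolerates ketone, ester and acetal, and the β-stereocentre is not involved.

**Step 9**
Reactants: 16 resorcinol
Product: 17 1,3-bis(methoxymethoxy)benzene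
Conditions: MOMCl (2.5 equiv), i-Pr2NEt (3 equiv), CH2Cl2, 0 °C → rt
Reagents that add atoms: chloromethyl methyl ether, COCCl
Why: Double Williamson-type MOM etherification of two unhindered phenols is routine.

**Step 10**
Reactants: 17 1,3-bis(methoxymethoxy)benzene
Product: 19 2,6-bis(methoxymethoxy)benzaldehyde, via aryllithium 18 (not isolated)
Conditions: n-BuLi (1.1 equiv), THF, 0 °C → rt, 1 h; DMF (1.5 equiv), 0 °C → rt; H2O
Reagents that add atoms: N,N-dimethylformamide, CN(C)C=O
Why: Directed ortho-metalation occurs at the position flanked by both OMOM groups, and formylation of the aryllithium with DMF gives the aldehyde.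

**Step 11**
Reactants: 15 2-acetyl-5-methoxy-3-(methoxymethoxy)-6-[(2R)-5-methyl-2-(prop-1-en-2-yl)hex-4-en-1-yl]phenyl acetate; 19 2,6-bis(methoxymethoxy)benzaldehyde
Product: 22 (E)-3-[2,6-bis(methoxymethoxy)phenyl]-1-{2-hydroxy-4-methoxy-6-(methoxymethoxy)-3-[(2R)-5-methyl-2-(prop-1-en-2-yl)hex-4-en-1-yl]phenyl}prop-2-en-1-one, via free phenol 20 (not isolated), via aldol adduct 21 (not isolated)
Conditions: 19 (1.2 equiv), KOH (50% aq, 10 equiv), EtOH, 0 °C → rt, 36 h, N2; cold citric acid to pH 6
Reagents that add atoms: none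
Why: Claisen–Schmidt aldol condensation: hydroxide first saponifies the aryl acetate, the methyl-ketone enolate adds to the non-enolisable aldehyde, and E1cB dehydration gives the E-chalcone, while MOM ethers and both alkenes are inert to base.

**Step 12**
Reactants: 22 the E-chalcone of step 11
Product: 23 (2RS)-2-[2,6-bis(methoxymethoxy)phenyl]-7-methoxy-5-(methoxymethoxy)-8-[(2R)-5-methyl-2-(prop-1-en-2-yl)hex-4-en-1-yl]chroman-4-one (about 1:1 mixture of the two C2 epimers)
Conditions: NaOAc (10 equiv), EtOH, reflux, 36 h; recovered 22 is recycled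
Reagents that add atoms: none
Why: Base-mediated intramolecular oxa-Michael addition of the only free phenol closes ring C to the 8-substituted flavanone alone (the other ortho oxygen is a MOM ether); C2 forms without control, so both epimers arise.

**Step 13**
Reactants: 23 the C2-epimer mixture of step 12
Product: 24 (2S)-2-[2,6-bis(methoxymethoxy)phenyl]-7-methoxy-5-(methoxymethoxy)-8-[(2R)-5-methyl-2-(prop-1-en-2-yl)hex-4-en-1-yl]chroman-4-one
Conditions: RuCl(p-cymene)[(R,R)-TsDPEN] (2 mol %), HCO2H/Et3N 5:2, EtOAc, rt, stopped at about 55% conversion; chromatography (ketone from alcohol)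
Reagents that add atoms: none
Why: Noyori-type asymmetric transfer hydrogenation used as a kinetic resolution: the (R,R) catalyst delivers 4R carbinols and is matched with the 2R epimer (cis-flavan-4-ol), so the 2S ketone is left behind and C2 is fixed as S; isolated alkenes are not reduced.

**Step 14**
Reactants: 24 the (2S)-tris-MOM flavanone of step 13
Product: 25 (2S)-2-(2,6-dihydroxyphenyl)-5-hydroxy-7-methoxy-8-[(2R)-5-methyl-2-(prop-1-en-2-yl)hex-4-en-1-yl]chroman-4-one (exiguaflavanone B)
Conditions: 3 M aq HCl/MeOH 1:4, 45 °C, about 2 h, stopped as soon as complete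
Reagents that add atoms: none
Why: Acid-catalysed acetal exchange removes all three MOM ethers; the side chain has no neighbouring free phenol to cyclise onto, and the short exposure limits alkene hydration and C2 epimerisation.

**Compound list**
1 | (4S)-4-benzyl-1,3-oxazolidin-2-one | O=C1N[C@@H](Cc2ccccc2)CO1 | starting material
2 | 3-methylbut-2-enoyl chloride | CC(C)=CC(Cl)=O | starting material
3 | lithium (4S)-4-benzyl-2-oxo-1,3-oxazolidin-3-ide | [Li+].O=C1[N-][C@@H](Cc2ccccc2)CO1 | intermediate
4 | (4S)-4-benzyl-3-(3-methylbut-2-enoyl)-1,3-oxazolidin-2-one | CC(C)=CC(=O)N1C(=O)OC[C@@H]1Cc1ccccc1 | intermediate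
5 | 1-bromo-3-methylbut-2-ene | CC(C)=CCBr | starting material
6 | sodium Z(O)-dienolate of 4 | [Na+].C=C(C)/C=C(\[O-])N1C(=O)OC[C@@H]1Cc1ccccc1 | intermediate
7 | (4S)-4-benzyl-3-[(2S)-5-methyl-2-(prop-1-en-2-yl)hex-4-enoyl]-1,3-oxazolidin-2-one | C=C(C)[C@H](CC=C(C)C)C(=O)N1C(=O)OC[C@@H]1Cc1ccccc1 | intermediate
8 | (2S)-5-methyl-2-(prop-1-en-2-yl)hex-4-en-1-ol | C=C(C)[C@H](CC=C(C)C)CO | intermediate
9 | (3S)-3-(iodomethyl)-2,6-dimethylhepta-1,5-diene | C=C(C)[C@H](CC=C(C)C)CI | intermediate
10 | 1-(2,6-dihydroxy-4-methoxyphenyl)ethan-1-one | CC(=O)c1c(O)cc(OC)cc1O | starting material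
11 | 1-[2-hydroxy-4-methoxy-6-(methoxymethoxy)phenyl]ethan-1-one | CC(=O)c1c(O)cc(OC)cc1OCOC | intermediate
12 | 1-[2-hydroxy-3-iodo-4-methoxy-6-(methoxymethoxy)phenyl]ethan-1-one | CC(=O)c1c(O)c(I)c(OC)cc1OCOC | intermediate
13 | 2-acetyl-6-iodo-5-methoxy-3-(methoxymethoxy)phenyl acetate | CC(=O)Oc1c(I)c(OC)cc(OCOC)c1C(C)=O | intermediate
14 | [(2S)-5-methyl-2-(prop-1-en-2-yl)hex-4-en-1-yl]zinc iodide | C=C(C)[C@H](CC=C(C)C)C[Zn]I | intermediate
15 | 2-acetyl-5-methoxy-3-(methoxymethoxy)-6-[(2R)-5-methyl-2-(prop-1-en-2-yl)hex-4-en-1-yl]phenyl acetate | C=C(C)[C@H](CC=C(C)C)Cc1c(OC)cc(OCOC)c(C(C)=O)c1OC(C)=O | intermediate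
16 | resorcinol | Oc1cccc(O)c1 | starting material
17 | 1,3-bis(methoxymethoxy)benzene | COCOc1cccc(OCOC)c1 | intermediate
18 | [2,6-bis(methoxymethoxy)phenyl]lithium | [Li]c1c(OCOC)cccc1OCOC | intermediate
19 | 2,6-bis(methoxymethoxy)benzaldehyde | O=Cc1c(OCOC)cccc1OCOC | intermediate
20 | 1-{2-hydroxy-4-methoxy-6-(methoxymethoxy)-3-[(2R)-5-methyl-2-(prop-1-en-2-yl)hex-4-en-1-yl]phenyl}ethan-1-one | C=C(C)[C@H](CC=C(C)C)Cc1c(OC)cc(OCOC)c(C(C)=O)c1O | intermediate
21 | 3-[2,6-bis(methoxymethoxy)phenyl]-3-hydroxy-1-{2-hydroxy-4-methoxy-6-(methoxymethoxy)-3-[(2R)-5-methyl-2-(prop-1-en-2-yl)hex-4-en-1-yl]phenyl}propan-1-one (both carbinol epimers) | C=C(C)[C@H](CC=C(C)C)Cc1c(OC)cc(OCOC)c(C(=O)CC(O)c2c(OCOC)cccc2OCOC)c1O | intermediate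
22 | (E)-3-[2,6-bis(methoxymethoxy)phenyl]-1-{2-hydroxy-4-methoxy-6-(methoxymethoxy)-3-[(2R)-5-methyl-2-(prop-1-en-2-yl)hex-4-en-1-yl]phenyl}prop-2-en-1-one | C=C(C)[C@H](CC=C(C)C)Cc1c(OC)cc(OCOC)c(C(=O)/C=C/c2c(OCOC)cccc2OCOC)c1O | intermediate
23 | (2RS)-2-[2,6-bis(methoxymethoxy)phenyl]-7-methoxy-5-(methoxymethoxy)-8-[(2R)-5-methyl-2-(prop-1-en-2-yl)hex-4-en-1-yl]chroman-4-one (C2 epimer mixture) | C=C(C)[C@H](CC=C(C)C)Cc1c(OC)cc(OCOC)c2c1OC(c1c(OCOC)cccc1OCOC)CC2=O | intermediate
24 | (2S)-2-[2,6-bis(methoxymethoxy)phenyl]-7-methoxy-5-(methoxymethoxy)-8-[(2R)-5-methyl-2-(prop-1-en-2-yl)hex-4-en-1-yl]chroman-4-one | C=C(C)[C@H](CC=C(C)C)Cc1c(OC)cc(OCOC)c2c1O[C@H](c1c(OCOC)cccc1OCOC)CC2=O | intermediate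
25 | exiguaflavanone B, (2S)-2-(2,6-dihydroxyphenyl)-5-hydroxy-7-methoxy-8-[(2R)-5-methyl-2-(prop-1-en-2-yl)hex-4-en-1-yl]chroman-4-one | C=C(C)[C@H](CC=C(C)C)Cc1c(OC)cc(O)c2c1O[C@H](c1c(O)cccc1O)CC2=O | target

**Step count**
Total: 14 steps. Longest linear sequence: 9 steps (steps 1, 2, 3, 4, 8, 11, 12, 13, 14).

**Steps most likely to fail, with fallbacks**

The first is step 8, the Negishi coupling. A β-branched alkylzinc has to couple with an aryl iodide flanked by two ortho substituents, so slow transmetalation, protodezincation or β-hydride elimination may cut the yield. The fallback is a B-alkyl Suzuki–Miyaura coupling that sets out from iodide 9 and the free iodophenol 12 and comes back to the route at 20. Iodide 9 is treated with t-BuLi (2.1 equiv, Et2O, −78 °C) to give [(2S)-5-methyl-2-(prop-1-en-2-yl)hex-4-en-1-yl]lithium F1. This is trapped with B-methoxy-9-BBN as the borinate lithium B-methoxy-B-[(2S)-5-methyl-2-(prop-1-en-2-yl)hex-4-en-1-yl]-9-borabicyclo[3.3.1]nonan-9-uide F2. F2 is coupled directly with 12 (PdCl2(dppf), K3PO4 aq, DMF/THF, rt → 50 °C). The product is phenol 20, which is isolated and taken into the condensation of step 11; the acetate 13 and the coupled acetate 15 are then not needed.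

The second is step 13, the kinetic resolution. The 5-OMOM group next to the carbonyl and the 2,6-disubstituted aryl at C2 may slow the hydride transfer or lower the selectivity. The fallback sets out from 23 and comes back at 24. The two C2 epimers are diastereomers and are separated by preparative HPLC on a cellulose- or amylose-carbamate chiral stationary phase, with no chemistry at C4. The wanted epimer is 24. The unwanted (2R)-2-[2,6-bis(methoxymethoxy)phenyl]-7-methoxy-5-(methoxymethoxy)-8-[(2R)-5-methyl-2-(prop-1-en-2-yl)hex-4-en-1-yl]chroman-4-one F3 is heated with NaOAc in EtOH. It re-equilibrates through chalcone 22 to the mixture 23 and is separated again.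

The third is step 14, the protic removal of three MOM ethers. Acid may hydrate or hydrochlorinate the prenyl and isopropenyl alkenes, or epimerise C2 by opening ring C at the electron-rich benzylic C–O bond. The fallback sets out from 24 and comes back at 25. It replaces protic acetal hydrolysis by silyl transfer: Me3SiOTf/2,2'-bipyridyl (CH2Cl2, 0 °C → rt) converts the aryl MOM ethers into the tris(trimethylsilyl) ether (2S)-7-methoxy-8-[(2R)-5-methyl-2-(prop-1-en-2-yl)hex-4-en-1-yl]-5-(trimethylsilyloxy)-2-[2,6-bis(trimethylsilyloxy)phenyl]chroman-4-one F4. F4 is hydrolysed with water/MeOH at neutral pH to 25 without free strong acid.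

**Further compounds**
F1 | step 8 | [(2S)-5-methyl-2-(prop-1-en-2-yl)hex-4-en-1-yl]lithium | C=C(C)[C@H](CC=C(C)C)C[Li]
F2 | step 8 | lithium B-methoxy-B-[(2S)-5-methyl-2-(prop-1-en-2-yl)hex-4-en-1-yl]-9-borabicyclo[3.3.1]nonan-9-uide | C=C(C)[C@H](CC=C(C)C)C[B-]1(OC)C2CCCC1CCC2.[Li+]
F3 | step 13 | (2R)-2-[2,6-bis(methoxymethoxy)phenyl]-7-methoxy-5-(methoxymethoxy)-8-[(2R)-5-methyl-2-(prop-1-en-2-yl)hex-4-en-1-yl]chroman-4-one | C=C(C)[C@H](CC=C(C)C)Cc1c(OC)cc(OCOC)c2c1O[C@@H](c1c(OCOC)cccc1OCOC)CC2=O
F4 | step 14 | (2S)-7-methoxy-8-[(2R)-5-methyl-2-(prop-1-en-2-yl)hex-4-en-1-yl]-5-(trimethylsilyloxy)-2-[2,6-bis(trimethylsilyloxy)phenyl]chroman-4-one | C=C(C)[C@H](CC=C(C)C)Cc1c(OC)cc(O[Si](C)(C)C)c2c1O[C@H](c1c(O[Si](C)(C)C)cccc1O[Si](C)(C)C)CC2=O
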